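## Retrosynthetic overview

1. The target is reached by desilylation at C9–O, after the C11 methyl is set by hydrogenation of an α-methylene lactone from its convex face.
2. Key step: one intramolecular chromium-mediated Nozaki–Hiyama (Barbier) 2-(methoxycarbonyl)allylation of the C6 enal forms the C6–C7 bond, both of its stereocentres, the ten-membered carbocycle and the cis-fused γ-lactone. The usual closures (ring-closing metathesis or vinyl halide/aldehyde coupling) are deliberately not used.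
3. The acyclic bromo-enoate/enal comes from cross-metathesis on a homoallylic alcohol; C3 and C9 are both set by Brown allylboration with the same reagent.
4. The Z C1=C10 alkene is locked in a temporary six-membered lactone made by ring-closing metathesis, then opened as a Weinreb amide; the (R)-2-methylbutanoate is attached right after opening.
5. Ring order: dihydropyranone (temporary, opened again), then the ten-membered carbocycle, then the γ-lactone in the same flask.

Assumption: atoms carry germacrane locants (ring C1–C10, C14 on C10, C15 on C4, lactone carbons C11–C13, C12 bound to O on C6), and metal alkoxides or adducts that are only hydrolysed on work-up are not numbered separately.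

## Route

Step 1
Reactants: 1 2,2-dimethoxyacetaldehyde (60% aqueous solution); 2 2-(triphenylphosphoranylidene)propanal
Product: 3 (E)-4,4-dimethoxy-2-methylbut-2-enal
Conditions: CH2Cl2, rt, 16 h
Reagents that add atoms: none
Why: Wittig olefination with a stabilised formyl ylide gives the (E)-trisubstituted enal (C6 cis to the C15 methyl), which is the C4=C5 geometry of the target.

Step 2
Reactants: 3 (E)-4,4-dimethoxy-2-methylbut-2-enal
Product: 4 (4S,5E)-7,7-dimethoxy-5-methylhepta-1,5-dien-4-ol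
Conditions: (−)-Ipc2BOMe, allylmagnesium bromide, Et2O, −78 °C; then 3; NaBO3·4H2O, THF/H2O
Reagents that add atoms: (−)-B-allyldiisopinocampheylborane (made from (−)-Ipc2BOMe and allylmagnesium bromide), C=CCB([C@@H]1C[C@@H]2C[C@H]([C@H]1C)C2(C)C)[C@@H]1C[C@@H]2C[C@H]([C@H]1C)C2(C)C
Why: Brown asymmetric allylboration; the reagent derived from (+)-α-pinene adds to the si face of the aldehyde through a chair transition state and sets C3 as S, and the acetal is inert.

Step 3
Reactants: 4 (4S,5E)-7,7-dimethoxy-5-methylhepta-1,5-dien-4-ol; 5 methacryloyl chloride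
Product: 6 (4S,5E)-7,7-dimethoxy-5-methylhepta-1,5-dien-4-yl 2-methylprop-2-enoate
Conditions: Et3N, DMAP (cat.), CH2Cl2, 0 °C
Reagents that add atoms: none
Why: DMAP-catalysed acylation of the secondary alcohol installs the methacrylate that supplies C9, C10 and C14, with no change at C3.

Step 4
Reactants: 6 (4S,5E)-7,7-dimethoxy-5-methylhepta-1,5-dien-4-yl 2-methylprop-2-enoate
Product: 7 (6S)-6-[(2E)-4,4-dimethoxybut-2-en-2-yl]-3-methyl-5,6-dihydro-2H-pyran-2-one
Conditions: second-generation Grubbs catalyst RuCl2(=CHPh)(PCy3)(H2IMes) (5 mol%), CH2Cl2 (5 mM), 40 °C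
Reagents that add atoms: none
Why: Ring-closing metathesis of the vinyl group with the methacrylate gives the six-membered unsaturated lactone, whose ring forces C1=C10 to be Z (C2 cis to C9); the trisubstituted C4=C5 alkene is a spectator.

Step 5
Reactants: 7 (6S)-6-[(2E)-4,4-dimethoxybut-2-en-2-yl]-3-methyl-5,6-dihydro-2H-pyran-2-one
Product: 8 (2Z,5S,6E)-5-hydroxy-N,8,8-trimethoxy-N,2,6-trimethylocta-2,6-dienamide
Conditions: MeNHOMe·HCl, iPrMgCl, THF, −20 → 0 °C
Reagents that add atoms: N,O-dimethylhydroxylamine hydrochloride, CNOC.Cl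
Why: Weinreb aminolysis (acyl substitution by the magnesium amide at the lactone carbonyl) opens the ring with the Z geometry kept and frees the C3 hydroxyl without a Lewis acid that could ionise the acetal.

Step 6
Reactants: 8 (2Z,5S,6E)-5-hydroxy-N,8,8-trimethoxy-N,2,6-trimethylocta-2,6-dienamide; 9 (R)-2-methylbutanoic acid
Product: 10 (2Z,5S,6E)-8,8-dimethoxy-1-[methoxy(methyl)amino]-2,6-dimethyl-1-oxoocta-2,6-dien-5-yl (2R)-2-methylbutanoate
Conditions: EDC·HCl, DMAP, CH2Cl2, 0 °C → rt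
Reagents that add atoms: none
Why: Steglich-type carbodiimide esterification acylates the C3 alcohol with retention at C3 and, at low temperature, without racemising the acid, so the final ester is in place before C9 exists and also blocks relactonisation.

Step 7
Reactants: 10 (2Z,5S,6E)-8,8-dimethoxy-1-[methoxy(methyl)amino]-2,6-dimethyl-1-oxoocta-2,6-dien-5-yl (2R)-2-methylbutanoate
Product: 11 (2E,4S,6Z)-1,1-dimethoxy-3,7-dimethyl-8-oxoocta-2,6-dien-4-yl (2R)-2-methylbutanoate
Conditions: Cp2Zr(H)Cl (1.5 equiv), THF, rt, 20 min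
Reagents that add atoms: none
Why: Schwartz-reagent reduction of the Weinreb amide stops at the aldehyde through a zirconated hemiaminal and leaves the ester, the acetal and the trisubstituted alkenes untouched, giving the (Z)-enal under neutral conditions.

Step 8
Reactants: 11 (2E,4S,6Z)-1,1-dimethoxy-3,7-dimethyl-8-oxoocta-2,6-dien-4-yl (2R)-2-methylbutanoate
Product: 12 (2E,4S,6Z,8S)-8-hydroxy-1,1-dimethoxy-3,7-dimethylundeca-2,6,10-trien-4-yl (2R)-2-methylbutanoate
Conditions: (−)-Ipc2BOMe, allylmagnesium bromide, Et2O, −78 °C; then 11; NaBO3·4H2O, THF/H2O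
Reagents that add atoms: (−)-B-allyldiisopinocampheylborane (made from (−)-Ipc2BOMe and allylmagnesium bromide), C=CCB([C@@H]1C[C@@H]2C[C@H]([C@H]1C)C2(C)C)[C@@H]1C[C@@H]2C[C@H]([C@H]1C)C2(C)C
Why: Second Brown allylboration; reagent-controlled si-face addition to the (Z)-enal at −78 °C (no base, so no Z/E leakage, and the ester is inert) sets C9 as S and brings in C8 and C7.

Step 9
Reactants: 12 (2E,4S,6Z,8S)-8-hydroxy-1,1-dimethoxy-3,7-dimethylundeca-2,6,10-trien-4-yl (2R)-2-methylbutanoate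
Product: 13 (2E,4S,6Z,8S)-8-(tert-butyldimethylsilyloxy)-1,1-dimethoxy-3,7-dimethylundeca-2,6,10-trien-4-yl (2R)-2-methylbutanoate
Conditions: TBSCl, imidazole, DMF, rt
Reagents that add atoms: TBSCl, CC(C)(C)[Si](C)(C)Cl
Why: Silylation protects the C9 alcohol so that it can neither alkylate the later allylic bromide nor quench the allylchromium; the chloride/imidazole conditions spare the acetal.

Step 10
Reactants: 13 (2E,4S,6Z,8S)-8-(tert-butyldimethylsilyloxy)-1,1-dimethoxy-3,7-dimethylundeca-2,6,10-trien-4-yl (2R)-2-methylbutanoate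
Product: 14 (2E,4S,6Z,8S)-8-(tert-butyldimethylsilyloxy)-3,7-dimethyl-1-oxoundeca-2,6,10-trien-4-yl (2R)-2-methylbutanoate
Conditions: PPTS (cat.), acetone/H2O 10:1, rt
Reagents that add atoms: water, O
Why: Mild acid hydrolysis of the allylic dimethyl acetal (through the stabilised oxocarbenium ion) frees the (E)-enal at C6 without touching the secondary silyl ether or the ester.

Step 11
Reactants: 14 (2E,4S,6Z,8S)-8-(tert-butyldimethylsilyloxy)-3,7-dimethyl-1-oxoundeca-2,6,10-trien-4-yl (2R)-2-methylbutanoate; 15 methyl 2-(bromomethyl)prop-2-enoate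
Product: 16 methyl (2Z,5S,6Z,9S,10E)-2-(bromomethyl)-5-(tert-butyldimethylsilyloxy)-6,10-dimethyl-9-[(2R)-2-methylbutanoyloxy]-12-oxododeca-2,6,10-trienoate
Conditions: second-generation Hoveyda–Grubbs catalyst RuCl2(=CH-C6H4-2-OiPr)(H2IMes) (10 mol%), 15 (8 equiv), CH2Cl2, 40 °C
Reagents that add atoms: none
Why: Olefin cross-metathesis of the only monosubstituted alkene with a 2-substituted acrylate (the reactivity class of methacrylates and methallyl halides) gives the trisubstituted enoate with C8 trans to the ester, while the two trisubstituted alkenes do not react.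

Step 12
Reactants: 16 methyl (2Z,5S,6Z,9S,10E)-2-(bromomethyl)-5-(tert-butyldimethylsilyloxy)-6,10-dimethyl-9-[(2R)-2-methylbutanoyloxy]-12-oxododeca-2,6,10-trienoate
Product: 19 (3S,6S,7S,9S)-9-(tert-butyldimethylsilyloxy)-3-[(2R)-2-methylbutanoyloxy]germacra-1(10)Z,4E,11(13)-trien-12,6-olide, via allylchromium dichloride 17 (not isolated), via chromium alkoxide 18 (not isolated)
Conditions: CrCl2 (10 equiv), THF, rt, 16 added over 12 h (final 2 mM); aq. NH4Cl
Reagents that add atoms: none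
Why: Intramolecular Nozaki–Hiyama (Barbier) allylation: divalent chromium reduces the allylic bromide to a trivalent allylchromium that adds 1,2 to the tethered enal through a chair transition state with C8 axial (C8 anti to the ester), which gives the syn C6/C7 adduct. The macrocyclic transition state with the C9 silyloxy and C3 acyloxy groups pseudo-equatorial is expected to select the face shown, and the syn alkoxide lactonises at once to the cis-fused α-methylene lactone.

Step 13
Reactants: 19 (3S,6S,7S,9S)-9-(tert-butyldimethylsilyloxy)-3-[(2R)-2-methylbutanoyloxy]germacra-1(10)Z,4E,11(13)-trien-12,6-olide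
Product: 20 (3S,6R,7S,9S,11R)-9-(tert-butyldimethylsilyloxy)-3-[(2R)-2-methylbutanoyloxy]germacra-1(10)Z,4E-dien-12,6-olide
Conditions: H2 (1 atm), RhCl(PPh3)3 (15 mol%), benzene/EtOH 1:1, rt
Reagents that add atoms: none
Why: Wilkinson hydrogenation reduces only the 1,1-disubstituted exocyclic alkene and delivers hydrogen to the convex face of the cis-fused lactone (anti to C5 and C8), setting C11 as R with the methyl cis to both ring bonds (the C6 descriptor changes from S to R only because the priorities change).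

Step 14
Reactants: 20 (3S,6R,7S,9S,11R)-9-(tert-butyldimethylsilyloxy)-3-[(2R)-2-methylbutanoyloxy]germacra-1(10)Z,4E-dien-12,6-olide
Product: 21 (3S,6R,7S,9S,11R)-9-hydroxy-3-[(2R)-2-methylbutanoyloxy]germacra-1(10)Z,4E-dien-12,6-olide (CNP0276536.2)
Conditions: HF·pyridine, pyridine, THF, 0 °C → rt
Reagents that add atoms: none
Why: Buffered fluoride desilylation frees the C9 alcohol under weakly acidic conditions that neither epimerise C11, migrate the ester, nor trigger transannular cyclisation of the 1,5-diene.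

## Compound list

1 | 2,2-dimethoxyacetaldehyde | COC(OC)C=O | starting material
2 | 2-(triphenylphosphoranylidene)propanal | CC(C=O)=P(c1ccccc1)(c1ccccc1)c1ccccc1 | starting material
3 | (E)-4,4-dimethoxy-2-methylbut-2-enal | COC(OC)/C=C(\C)C=O | intermediate
4 | (4S,5E)-7,7-dimethoxy-5-methylhepta-1,5-dien-4-ol | C=CC[C@H](O)/C(C)=C/C(OC)OC | intermediate
5 | methacryloyl chloride | C=C(C)C(=O)Cl | starting material
6 | (4S,5E)-7,7-dimethoxy-5-methylhepta-1,5-dien-4-yl 2-methylprop-2-enoate | C=CC[C@H](OC(=O)C(C)=C)/C(C)=C/C(OC)OC | intermediate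
7 | (6S)-6-[(2E)-4,4-dimethoxybut-2-en-2-yl]-3-methyl-5,6-dihydro-2H-pyran-2-one | CC1=CC[C@@H](/C(C)=C/C(OC)OC)OC1=O | intermediate
8 | (2Z,5S,6E)-5-hydroxy-N,8,8-trimethoxy-N,2,6-trimethylocta-2,6-dienamide | CON(C)C(=O)/C(C)=C\C[C@H](O)/C(C)=C/C(OC)OC | intermediate
9 | (R)-2-methylbutanoic acid | CC[C@@H](C)C(=O)O | starting material
10 | (2Z,5S,6E)-8,8-dimethoxy-1-[methoxy(methyl)amino]-2,6-dimethyl-1-oxoocta-2,6-dien-5-yl (2R)-2-methylbutanoate | CC[C@@H](C)C(=O)O[C@@H](C/C=C(/C)C(=O)N(C)OC)/C(C)=C/C(OC)OC | intermediate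
11 | (2E,4S,6Z)-1,1-dimethoxy-3,7-dimethyl-8-oxoocta-2,6-dien-4-yl (2R)-2-methylbutanoate | CC[C@@H](C)C(=O)O[C@@H](C/C=C(/C)C=O)/C(C)=C/C(OC)OC | intermediate
12 | (2E,4S,6Z,8S)-8-hydroxy-1,1-dimethoxy-3,7-dimethylundeca-2,6,10-trien-4-yl (2R)-2-methylbutanoate | CC[C@@H](C)C(=O)O[C@@H](C/C=C(/C)[C@@H](O)CC=C)/C(C)=C/C(OC)OC | intermediate
13 | (2E,4S,6Z,8S)-8-(tert-butyldimethylsilyloxy)-1,1-dimethoxy-3,7-dimethylundeca-2,6,10-trien-4-yl (2R)-2-methylbutanoate | CC[C@@H](C)C(=O)O[C@@H](C/C=C(/C)[C@@H](O[Si](C)(C)C(C)(C)C)CC=C)/C(C)=C/C(OC)OC | intermediate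
14 | (2E,4S,6Z,8S)-8-(tert-butyldimethylsilyloxy)-3,7-dimethyl-1-oxoundeca-2,6,10-trien-4-yl (2R)-2-methylbutanoate | CC[C@@H](C)C(=O)O[C@@H](C/C=C(/C)[C@@H](O[Si](C)(C)C(C)(C)C)CC=C)/C(C)=C/C=O | intermediate
15 | methyl 2-(bromomethyl)prop-2-enoate | C=C(CBr)C(=O)OC | starting material
16 | methyl (2Z,5S,6Z,9S,10E)-2-(bromomethyl)-5-(tert-butyldimethylsilyloxy)-6,10-dimethyl-9-[(2R)-2-methylbutanoyloxy]-12-oxododeca-2,6,10-trienoate | CC[C@@H](C)C(=O)O[C@@H](C/C=C(/C)[C@@H](O[Si](C)(C)C(C)(C)C)C/C=C(/C(=O)OC)CBr)/C(C)=C/C=O | intermediate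
17 | allylchromium dichloride from 16 (C13–CrCl2 in place of C13–Br, trivalent chromium) | CC[C@@H](C)C(=O)O[C@@H](C/C=C(/C)[C@@H](O[Si](C)(C)C(C)(C)C)C/C=C(/C(=O)OC)C[Cr](Cl)Cl)/C(C)=C/C=O | intermediate
18 | chromium alkoxide of the cyclised hydroxy ester: ten-membered ring closed at C6–C7, C6–O–CrCl2, C7 bearing the methyl acrylate unit, (3S,6S,7S,9S) | CC[C@@H](C)C(=O)O[C@H]1C/C=C(/C)[C@@H](O[Si](C)(C)C(C)(C)C)C[C@H]([C@H](/C=C/1C)O[Cr](Cl)Cl)C(=C)C(=O)OC | intermediate
19 | (3S,6S,7S,9S)-9-(tert-butyldimethylsilyloxy)-3-[(2R)-2-methylbutanoyloxy]germacra-1(10)Z,4E,11(13)-trien-12,6-olide (cis-fused α-methylene lactone) | CC[C@@H](C)C(=O)O[C@H]1C/C=C(/C)[C@@H](O[Si](C)(C)C(C)(C)C)C[C@@H]2[C@H](/C=C/1C)OC(=O)C2=C | intermediate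
20 | (3S,6R,7S,9S,11R)-9-(tert-butyldimethylsilyloxy)-3-[(2R)-2-methylbutanoyloxy]germacra-1(10)Z,4E-dien-12,6-olide | CC[C@@H](C)C(=O)O[C@H]1C/C=C(/C)[C@@H](O[Si](C)(C)C(C)(C)C)C[C@@H]2[C@H](/C=C/1C)OC(=O)[C@@H]2C | intermediate
21 | (3S,6R,7S,9S,11R)-9-hydroxy-3-[(2R)-2-methylbutanoyloxy]germacra-1(10)Z,4E-dien-12,6-olide; systematic: (3R,3aS,5S,6Z,9S,10E,11aR)-5-hydroxy-3,6,10-trimethyl-2-oxo-2,3,3a,4,5,8,9,11a-octahydrocyclodeca[b]furan-9-yl (2R)-2-methylbutanoate | CC[C@@H](C)C(=O)O[C@H]1C/C=C(/C)[C@@H](O)C[C@@H]2[C@H](/C=C/1C)OC(=O)[C@@H]2C | target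

## Step count and risk

Total steps: 14. Longest linear sequence: 14 (fully linear from 1 and 2).

**Step 12 (macrocyclisation).** The cis C6/C7 relationship follows from the allylmetal geometry, but which aldehyde face reacts rests on macrocyclic control by C3 and C9 and has not been modelled; ten-membered ring closure can also lose to oligomerisation. The fallback sets out from alcohol 4 and rejoins at 19:
- 4 is esterified with acid 9 (EDC·HCl, DMAP) to the (R)-2-methylbutanoate ester F1, and its acetal is hydrolysed (PPTS, acetone/H2O) to the enal F2.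
- Separately, methacrolein and (−)-B-allyldiisopinocampheylborane give (3S)-2-methylhexa-1,5-dien-3-ol F3, which is silylated (TBSCl, imidazole) to the silyl ether F4.
- Cross-metathesis of the monosubstituted alkene of F4 with 15 gives the bromo-enoate F5.
- An intermolecular CrCl2-mediated 2-(methoxycarbonyl)allylation of F2 with F5 gives the cis-lactone diene F6. It is run with a stoichiometric chiral sulfonamide ligand on chromium to steer the aldehyde face; otherwise the two cis diastereomers are separated.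
- Ring-closing metathesis of the vinyl and isopropenyl groups of F6 (second-generation Grubbs catalyst RuCl2(=CHPh)(PCy3)(H2IMes), dilute toluene, 80 °C) closes the ten-membered ring at C1=C10, where the ring favours the Z alkene, and gives 19.

**Step 11 (cross-metathesis).** The partner is an electron-poor 1,1-disubstituted alkene carrying an allylic bromide, so conversion may be low and homodimer of 14 may dominate. The fallback sets out from enal 11 and rejoins at 16:
- A catalytic asymmetric Mukaiyama acetate aldol of 11 with the trimethylsilyl ketene acetal of S-ethyl thioacetate (Ti(OiPr)4/BINOL, enantiomer chosen for the 9S carbinol) gives the β-hydroxy thioester F7.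
- TBSCl/imidazole gives the silyl ether F8, and Fukuyama reduction (Et3SiH, Pd/C, acetone) gives the aldehyde F9 without touching the ester.
- A Morita–Baylis–Hillman reaction with methyl acrylate (DABCO) gives the allylic alcohol F10 (both C7 epimers serve).
- Acetal hydrolysis (PPTS, acetone/H2O) gives the enal F11.
- NBS/Me2S converts the allylic alcohol with SN2′ transposition into the (Z)-bromide 16.

**Step 5 (lactone opening).** The (Z)-δ-hydroxy Weinreb amide can relactonise, and the magnesium amide may add in conjugate fashion. The fallback sets out from lactone 7 and rejoins at enal 11: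
- iBu2AlH (excess, CH2Cl2, −78 °C) reduces 7 to the (2Z)-diol F12.
- TESCl/imidazole silylates only the primary allylic alcohol to give the silyl ether F13.
- Esterification of the C3 alcohol with 9 (EDC·HCl, DMAP) gives the ester F14.
- PPTS in MeOH removes the triethylsilyl group to give the allylic alcohol F15.
- MnO2 (CH2Cl2) oxidises it to the (Z)-enal 11.

Further compounds
F1 | step 12 | (4S,5E)-7,7-dimethoxy-5-methylhepta-1,5-dien-4-yl (2R)-2-methylbutanoate | CC[C@@H](C)C(=O)O[C@@H](CC=C)/C(C)=C/C(OC)OC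
F2 | step 12 | (4S,5E)-5-methyl-7-oxohepta-1,5-dien-4-yl (2R)-2-methylbutanoate | CC[C@@H](C)C(=O)O[C@@H](CC=C)/C(C)=C/C=O
F3 | step 12 | (3S)-2-methylhexa-1,5-dien-3-ol | C=C(C)[C@@H](O)CC=C
F4 | step 12 | tert-butyldimethyl{[(3S)-2-methylhexa-1,5-dien-3-yl]oxy}silane | C=C(C)[C@@H](O[Si](C)(C)C(C)(C)C)CC=C
F5 | step 12 | methyl (2Z,5S)-2-(bromomethyl)-5-(tert-butyldimethylsilyloxy)-6-methylhepta-2,6-dienoate | C=C(C)[C@@H](O[Si](C)(C)C(C)(C)C)C/C=C(/C(=O)OC)CBr
F6 | step 12 | cis-4,5-disubstituted α-methylene-γ-butyrolactone: C6 bears the (E)-C4(Me)=C5 chain with the C3 (2R)-2-methylbutanoate and allyl group, C7 bears CH2–C9H(OTBS)–isopropenyl, stereocentres as in 19 | CC[C@@H](C)C(=O)O[C@@H](CC=C)/C(C)=C/[C@@H]1OC(=O)C(=C)[C@@H]1C[C@H](O[Si](C)(C)C(C)(C)C)C(C)=C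
F7 | step 11 | S-ethyl (3S,4Z,7S,8E)-3-hydroxy-10,10-dimethoxy-4,8-dimethyl-7-[(2R)-2-methylbutanoyloxy]deca-4,8-dienethioate | CC[C@@H](C)C(=O)O[C@@H](C/C=C(/C)[C@@H](O)CC(=O)SCC)/C(C)=C/C(OC)OC
F8 | step 11 | S-ethyl (3S,4Z,7S,8E)-3-(tert-butyldimethylsilyloxy)-10,10-dimethoxy-4,8-dimethyl-7-[(2R)-2-methylbutanoyloxy]deca-4,8-dienethioate | CC[C@@H](C)C(=O)O[C@@H](C/C=C(/C)[C@@H](O[Si](C)(C)C(C)(C)C)CC(=O)SCC)/C(C)=C/C(OC)OC
F9 | step 11 | (2E,4S,6Z,8S)-8-(tert-butyldimethylsilyloxy)-1,1-dimethoxy-3,7-dimethyl-10-oxodeca-2,6-dien-4-yl (2R)-2-methylbutanoate | CC[C@@H](C)C(=O)O[C@@H](C/C=C(/C)[C@@H](O[Si](C)(C)C(C)(C)C)CC=O)/C(C)=C/C(OC)OC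
F10 | step 11 | methyl (5S,6Z,9S,10E)-5-(tert-butyldimethylsilyloxy)-3-hydroxy-12,12-dimethoxy-6,10-dimethyl-2-methylidene-9-[(2R)-2-methylbutanoyloxy]dodeca-6,10-dienoate (both C3 epimers) | CC[C@@H](C)C(=O)O[C@@H](C/C=C(/C)[C@@H](O[Si](C)(C)C(C)(C)C)CC(O)C(=C)C(=O)OC)/C(C)=C/C(OC)OC
F11 | step 11 | methyl (5S,6Z,9S,10E)-5-(tert-butyldimethylsilyloxy)-3-hydroxy-6,10-dimethyl-2-methylidene-9-[(2R)-2-methylbutanoyloxy]-12-oxododeca-6,10-dienoate (both C3 epimers) | CC[C@@H](C)C(=O)O[C@@H](C/C=C(/C)[C@@H](O[Si](C)(C)C(C)(C)C)CC(O)C(=C)C(=O)OC)/C(C)=C/C=O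
F12 | step 5 | (2Z,5S,6E)-8,8-dimethoxy-2,6-dimethylocta-2,6-diene-1,5-diol | OC/C(C)=C\C[C@H](O)/C(C)=C/C(OC)OC
F13 | step 5 | (2E,4S,6Z)-1,1-dimethoxy-3,7-dimethyl-8-(triethylsilyloxy)octa-2,6-dien-4-ol | CC[Si](CC)(CC)OC/C(C)=C\C[C@H](O)/C(C)=C/C(OC)OC
F14 | step 5 | (2E,4S,6Z)-1,1-dimethoxy-3,7-dimethyl-8-(triethylsilyloxy)octa-2,6-dien-4-yl (2R)-2-methylbutanoate | CC[C@@H](C)C(=O)O[C@@H](C/C=C(/C)CO[Si](CC)(CC)CC)/C(C)=C/C(OC)OC
F15 | step 5 | (2E,4S,6Z)-8-hydroxy-1,1-dimethoxy-3,7-dimethylocta-2,6-dien-4-yl (2R)-2-methylbutanoate | CC[C@@H](C)C(=O)O[C@@H](C/C=C(/C)CO)/C(C)=C/C(OC)OC
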